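## Retrosynthetic overview
1. The free acid comes from a CH2CH2OH side chain on the quaternary carbon by a final oxidation. Ester and acid never need to be told apart, because their carbons come from different reagents.
2. Both rings come from an acyclic triene ester in one cationic cascade. CH2O·Me2AlCl adds to an isopropenyl CH2, the (E)-alkene closes the cyclohexane (ring B) first, and the tertiary oxygen then closes the tetrahydropyran (ring C). Bonds formed: C1–C2, C9–C10, C8–O.
3. The triene ester comes from the isobutyrate of 12-hydroxynerolidol by a reagent-controlled Ireland–Claisen rearrangement (hindered C4–C5 bond, C5 stereocentre).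
4. 12-Hydroxynerolidol comes from (R)-nerolidol by allylic oxidation. (R)-Nerolidol comes from (E,E)-farnesol by Sharpless epoxidation and reductive epoxide opening (C13 stereocentre).

Assumption: positions use labdane numbering (C13 carbinol carbon, C8=C9 central alkene, C5 carbon bearing CMe2CO2Me, C10 quaternary carbon, C1–C2 the CH2CO2H arm, C3–C4 ester carbon and CMe2), and the (R,R)-controller of step 5 is assumed to give the 3S acid by analogy with (E)-crotyl esters (its antipode is equally available).

## Route

Step 1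
Reactants: 1 (2E,6E)-farnesol
Product: 2 [(2R,3R)-3-[(3E)-4,8-dimethylnona-3,7-dienyl]-3-methyloxiran-2-yl]methanol
Conditions: Ti(OiPr)4 (5 mol %), D-(−)-diethyl tartrate (6 mol %), t-BuOOH (2 equiv), 4 Å molecular sieves, CH2Cl2, −20 °C
Reagents that add atoms: tert-butyl hydroperoxide, CC(C)(C)OO
Why: Sharpless asymmetric epoxidation, in which the titanium tartrate binds the allylic alcohol so that only that alkene reacts, and the D-(−)-tartrate gives the 2R,3R epoxide whose quaternary carbon becomes C13.

Step 2
Reactants: 2 [(2R,3R)-3-[(3E)-4,8-dimethylnona-3,7-dienyl]-3-methyloxiran-2-yl]methanol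
Product: 4 (3R,6E)-nerolidol, via epoxy iodide 3 (not isolated)
Conditions: PPh3, I2, imidazole, THF, 0 °C; then Zn dust, AcOH (2 equiv), same flask, 0 °C to rt
Reagents that add atoms: none
Why: Appel iodination followed by zinc-induced reductive β-elimination (Boord-type epoxide opening) breaks only the secondary C–O bond, so the quaternary C–O bond and its configuration pass unchanged into the tertiary allylic alcohol.

Step 3
Reactants: 4 (3R,6E)-nerolidol
Product: 5 (2E,6E,10R)-2,6,10-trimethyldodeca-2,6,11-triene-1,10-diol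
Conditions: SeO2 (0.2 equiv), t-BuOOH (3 equiv), salicylic acid (0.1 equiv), CH2Cl2, 0 °C to rt, stopped at about 70 % conversion
Reagents that add atoms: tert-butyl hydroperoxide, CC(C)(C)OO
Why: Riley allylic oxidation (ene reaction, then [2,3]-sigmatropic shift) prefers the (E)-methyl group of the terminal, least hindered trisubstituted alkene and gives the (E)-allylic alcohol without touching C13.

Step 4
Reactants: 5 (2E,6E,10R)-2,6,10-trimethyldodeca-2,6,11-triene-1,10-diol; 6 isobutyryl chloride
Product: 8 (2E,6E,10R)-2,6,10-trimethyl-10-(triethylsilyloxy)dodeca-2,6,11-trien-1-yl 2-methylpropanoate, via hydroxy ester 7 (not isolated)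
Conditions: 6 (1.05 equiv), Et3N, 4-(dimethylamino)pyridine (5 mol %), CH2Cl2, −20 °C; then 2,6-lutidine, Et3SiOTf, −78 to 0 °C, same flask
Reagents that add atoms: isobutyryl chloride (6), CC(C)C(=O)Cl; triethylsilyl trifluoromethanesulfonate, CC[Si](CC)(CC)OS(=O)(=O)C(F)(F)F
Why: Nucleophile-catalysed acylation takes only the primary allylic alcohol, and silyl triflate then caps the tertiary one, which keeps the Lewis acids of steps 5 and 6 off a free tertiary allylic alcohol, and the silyl group is shed during step 6.

Step 5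
Reactants: 8 (2E,6E,10R)-2,6,10-trimethyl-10-(triethylsilyloxy)dodeca-2,6,11-trien-1-yl 2-methylpropanoate
Product: 12 methyl (3S,6E,10R)-2,2,6,10-tetramethyl-3-(prop-1-en-2-yl)-10-(triethylsilyloxy)dodeca-6,11-dienoate, via boron ketene acetal 9 (not isolated), via acyloxyborane 10 (not isolated), via silyl ether acid 11 (not isolated)
Conditions: (1R,2R)-N,N'-bis[3,5-bis(trifluoromethyl)benzenesulfonyl]-1,2-diphenylethane-1,2-diamine + BBr3 (1.3 equiv each), CH2Cl2, rt, evaporate; then 8, Et3N (4 equiv), toluene–hexane, −78 °C to 4 °C, 3 d; aqueous work-up (base extraction, citric acid to pH 4); crude acid, Me3SiCHN2, toluene–MeOH, 0 °C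
Reagents that add atoms: (trimethylsilyl)diazomethane, C[Si](C)(C)C=[N+]=[N-]
Why: Proposed new method: soft enolisation with the chiral 2-bromo-1,3,2-diazaborolidine gives a boron ketene acetal with no E/Z issue, whose chair [3,3] shift forms the C4–C5 bond and the isopropenyl group while the C2-symmetric sulfonamide shell blocks one face of the (E)-allyl unit and so sets C5 as 3S; the closest known reaction type is the enantioselective boron Ireland–Claisen rearrangement of achiral (E)-crotyl, geranyl and farnesyl esters, extended here to an isobutyrate, and the diazomethane esterification touches no stereocentre.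

Step 6
Reactants: 12 methyl (3S,6E,10R)-2,2,6,10-tetramethyl-3-(prop-1-en-2-yl)-10-(triethylsilyloxy)dodeca-6,11-dienoate; 13 paraformaldehyde (source of formaldehyde)
Product: 14 methyl 2-[(2R,4aS,5R,6S,8aS)-2-ethenyl-5-(2-hydroxyethyl)-2,5,8a-trimethyloctahydro-2H-chromen-6-yl]-2-methylpropanoate
Conditions: 13 (2 equiv as CH2O) + Me2AlCl (3 equiv), CH2Cl2, 0 °C, 30 min; then 12, −78 to −30 °C; aq. potassium sodium tartrate, then aq. citric acid wash
Reagents that add atoms: formaldehyde from paraformaldehyde (13), C=O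
Why: Proposed new method: the pre-formed CH2O·Me2AlCl complex should add to the exposed terminal CH2 of the isopropenyl group (the vinyl group is inert), the tertiary C10 cation, reversibly buffered by the ester carbonyl on the face syn to C4, is captured anti to the equatorial CMe2CO2Me group by the (E)-C8=C9 alkene in a chair, and the C8 cation is closed by the silyl ether oxygen with loss of Et3SiCl, so C10 (methyl axial, new side chain equatorial), C9 and C8 (trans fusion from the E alkene) are all set from C5 while C13 is carried over; the closest known reaction types are the Me2AlCl-promoted Prins/ene addition of formaldehyde to 1,1-disubstituted alkenes, intermolecular acetal-initiated polyene cyclisation, and the bromonium- or mercury-induced bicyclisation of nerolidol to caparrapi oxides.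

Step 7
Reactants: 14 methyl 2-[(2R,4aS,5R,6S,8aS)-2-ethenyl-5-(2-hydroxyethyl)-2,5,8a-trimethyloctahydro-2H-chromen-6-yl]-2-methylpropanoate
Product: 15 2-[(2R,4aS,5R,6S,8aS)-2-ethenyl-6-(1-methoxy-2-methyl-1-oxopropan-2-yl)-2,5,8a-trimethyloctahydro-2H-chromen-5-yl]acetic acid
Conditions: 2,2,6,6-tetramethylpiperidin-1-oxyl (20 mol %), PhI(OAc)2 (2.5 equiv), MeCN–H2O 1:1, rt
Reagents that add atoms: water, O
Why: Oxoammonium (TEMPO) oxidation takes the primary alcohol through the aldehyde hydrate to the acid under near-neutral conditions that leave the vinyl group, the tertiary allylic ether, the hindered methyl ester and all five stereocentres untouched.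

## Compound list
1 | (2E,6E)-farnesol | OC/C=C(\C)CC/C=C(\C)CCC=C(C)C | starting material
2 | (2R,3R)-2,3-epoxyfarnesol | OC[C@H]1O[C@]1(C)CC/C=C(\C)CCC=C(C)C | intermediate
3 | (2S,3R)-2,3-epoxyfarnesyl iodide (same spatial arrangement as 2) | IC[C@H]1O[C@]1(C)CC/C=C(\C)CCC=C(C)C | intermediate
4 | (3R,6E)-nerolidol | C=C[C@@](O)(C)CC/C=C(\C)CCC=C(C)C | intermediate
5 | (2E,6E,10R)-2,6,10-trimethyldodeca-2,6,11-triene-1,10-diol | C=C[C@@](O)(C)CC/C=C(\C)CC/C=C(\C)CO | intermediate
6 | isobutyryl chloride | CC(C)C(=O)Cl | starting material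
7 | (2E,6E,10R)-10-hydroxy-2,6,10-trimethyldodeca-2,6,11-trien-1-yl 2-methylpropanoate | C=C[C@@](O)(C)CC/C=C(\C)CC/C=C(\C)COC(=O)C(C)C | intermediate
8 | triethylsilyl ether of 7 | C=C[C@@](O[Si](CC)(CC)CC)(C)CC/C=C(\C)CC/C=C(\C)COC(=O)C(C)C | intermediate
9 | boron ketene acetal of 8 carrying the (R,R)-diazaborolidine | C=C[C@@](O[Si](CC)(CC)CC)(C)CC/C=C(\C)CC/C=C(\C)COC(OB1N(S(=O)(=O)c2cc(C(F)(F)F)cc(C(F)(F)F)c2)[C@H](c2ccccc2)[C@@H](c2ccccc2)N1S(=O)(=O)c1cc(C(F)(F)F)cc(C(F)(F)F)c1)=C(C)C | intermediate
10 | rearranged acyloxyborane (3S) | C=C[C@@](O[Si](CC)(CC)CC)(C)CC/C=C(\C)CC[C@@H](C(C)=C)C(C)(C)C(=O)OB1N(S(=O)(=O)c2cc(C(F)(F)F)cc(C(F)(F)F)c2)[C@H](c2ccccc2)[C@@H](c2ccccc2)N1S(=O)(=O)c1cc(C(F)(F)F)cc(C(F)(F)F)c1 | intermediate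
11 | (3S,6E,10R)-2,2,6,10-tetramethyl-3-(prop-1-en-2-yl)-10-(triethylsilyloxy)dodeca-6,11-dienoic acid | C=C[C@@](O[Si](CC)(CC)CC)(C)CC/C=C(\C)CC[C@@H](C(C)=C)C(C)(C)C(=O)O | intermediate
12 | methyl ester of 11 | C=C[C@@](O[Si](CC)(CC)CC)(C)CC/C=C(\C)CC[C@@H](C(C)=C)C(C)(C)C(=O)OC | intermediate
13 | paraformaldehyde (reacts as formaldehyde) | C=O | starting material
14 | bicyclic primary alcohol (2R,4aS,5R,6S,8aS) | C=C[C@@]1(C)CC[C@H]2[C@](C)(CCO)[C@@H](C(C)(C)C(=O)OC)CC[C@]2(C)O1 | intermediate
15 | CNP0280657.1 (2R,4aS,5R,6S,8aS; labdane 13R,9S,10R,5S,8S) | C=C[C@@]1(C)CC[C@H]2[C@](C)(CC(=O)O)[C@@H](C(C)(C)C(=O)OC)CC[C@]2(C)O1 | target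

Total step count: 7. Longest linear sequence: 7.

## Steps most likely to fail

**Step 6 (key cascade).**
- The zwitterion may lose a proton (plain ene product).
- The ester carbonyl may trap C10 for good as a γ-lactone.
- Formaldehyde may attack the C8=C9 alkene instead.

The fallback sets out from 12 and comes back at 15. It replaces the carbon electrophile by a metal and brings in C2 afterwards as CO. Compound 12 is treated with the Hg(OTf)2–N,N-dimethylaniline complex in MeNO2 at −20 °C and then with aqueous NaCl. Divalent mercury selects 1,1-disubstituted over trisubstituted and hindered vinyl alkenes. The same chair cascade then gives the chloromercurial with CH2HgCl in place of the CH2CH2OH group of 14, F1. Its neopentyl C–Hg bond has no β-hydrogen and no β-oxygen. Transmetalation with Li2PdCl4 under CO (1 atm) in THF–H2O therefore gives an acylpalladium species that water cleaves to 15 directly, and step 7 is not needed.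

**Step 5 (reagent-controlled Claisen).**
- Enolisation of the isobutyrate may be slow.
- The level and sense of induction are untested.

The fallback sets out from 5 and comes back at 14. It gives up reagent control in favour of a one-step rearrangement and a later separation of diastereomers.
- Compound 5 is heated with trimethyl orthoisobutyrate (1.5 equiv) and catalytic propionic acid in xylene at 135 °C (Johnson–Claisen).
- The reaction runs through the mixed ketene acetal F2.
- It gives the hydroxy ester methyl (3S,6E,10R)-10-hydroxy-2,2,6,10-tetramethyl-3-(prop-1-en-2-yl)dodeca-6,11-dienoate F3 together with its 3R epimer F4, in about a 1:1 ratio.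
- The pair is taken through the conditions of step 6 with one more equivalent of Me2AlCl for the free alcohol.
- F3 gives 14. F4 gives the (2R,4aR,5S,6R,8aR) diastereomer of 14, F5, which is removed by chromatography because C13 is already a single configuration.

**Step 3 (allylic oxidation).**
- The yield is usually modest.
- Over-oxidation to the enal and oxidation next to the inner alkene cost material.

The fallback sets out from 4 and comes back at 5. It replaces C–H oxidation by truncation and rebuilding of the chain end.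
- N-Bromosuccinimide in aqueous THF attacks the terminal alkene selectively to give the bromohydrin (3R,6E)-10-bromo-3,7,11-trimethyldodeca-1,6-diene-3,11-diol F6.
- K2CO3 in MeOH closes it to the epoxide (3R,6E)-10,11-epoxy-3,7,11-trimethyldodeca-1,6-dien-3-ol F7.
- HIO4 in THF–Et2O cleaves the epoxide to the aldehyde (4E,8R)-8-hydroxy-4,8-dimethyldeca-4,9-dienal F8.
- The stabilised ylide Ph3P=C(CH3)CO2Et gives ethyl (2E,6E,10R)-10-hydroxy-2,6,10-trimethyldodeca-2,6,11-trienoate F9.
- iBu2AlH in CH2Cl2 at −78 °C reduces F9 to 5.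

## Further compounds
F1 | step 6 | chloromercurial, CH2HgCl in place of the CH2CH2OH of 14 (same spatial arrangement) | C=C[C@@]1(C)CC[C@H]2[C@](C)(C[Hg]Cl)[C@@H](C(C)(C)C(=O)OC)CC[C@]2(C)O1
F2 | step 5 | mixed methyl allyl ketene acetal of isobutyric acid from 5 | C=C[C@@](O)(C)CC/C=C(\C)CC/C=C(\C)COC(OC)=C(C)C
F3 | step 5 | methyl (3S,6E,10R)-10-hydroxy-2,2,6,10-tetramethyl-3-(prop-1-en-2-yl)dodeca-6,11-dienoate | C=C[C@@](O)(C)CC/C=C(\C)CC[C@@H](C(C)=C)C(C)(C)C(=O)OC
F4 | step 5 | methyl (3R,6E,10R)-10-hydroxy-2,2,6,10-tetramethyl-3-(prop-1-en-2-yl)dodeca-6,11-dienoate | C=C[C@@](O)(C)CC/C=C(\C)CC[C@H](C(C)=C)C(C)(C)C(=O)OC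
F5 | step 5 | (2R,4aR,5S,6R,8aR) diastereomer of 14 | C=C[C@@]1(C)CC[C@@H]2[C@@](C)(CCO)[C@H](C(C)(C)C(=O)OC)CC[C@@]2(C)O1
F6 | step 3 | (3R,6E)-10-bromo-3,7,11-trimethyldodeca-1,6-diene-3,11-diol (both epimers at the bromide carbon) | C=C[C@@](O)(C)CC/C=C(\C)CCC(Br)C(C)(C)O
F7 | step 3 | (3R,6E)-10,11-epoxy-3,7,11-trimethyldodeca-1,6-dien-3-ol (both epoxide epimers) | C=C[C@@](O)(C)CC/C=C(\C)CCC1OC1(C)C
F8 | step 3 | (4E,8R)-8-hydroxy-4,8-dimethyldeca-4,9-dienal | C=C[C@@](O)(C)CC/C=C(\C)CCC=O
F9 | step 3 | ethyl (2E,6E,10R)-10-hydroxy-2,6,10-trimethyldodeca-2,6,11-trienoate | C=C[C@@](O)(C)CC/C=C(\C)CC/C=C(\C)C(=O)OCC
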